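Everything rests on disconnecting ring A at C1–C5. Quaternary C1 and carbinol C5 are neighbours in ring A, and C1 also carries C1′, the future ring B carbinol, at carbonyl level: an aldol pattern (C1′–C1–C5–O) inside the cyclopentane. A samarium diiodide Reformatsky closure of an acyclic α-bromo ester aldehyde should form this bond, close ring A and set C1 and C5 in one operation, steered by a single preset centre, the C3 silyl ether. The precursor is a tert-butyl 2-bromo ester (both C1 epimers, which converge) with gem-dimethyl C2, (R)-configured C3–OTBS and a C5 aldehyde. Ring B is then built on C1′ and halogenated under tether control.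

Key step: step 9

Remark (labels): atoms keep the target labels throughout, also in acyclic precursors: ring A C1 (quaternary, methyl), C2 (gem-dimethyl), C3 (CHBr), C4, C5 (CHOH); ring B C1′ (carbinol), C2′, C3′ (CHBr), C4′ (CMeCl), C5′, C6′; "up" is the ring A face of the C1 methyl group.
Remark (ester): the ester is carried as the tert-butyl ester, because with a methyl ester the C3 hydroxyl freed in step 6 would close onto C1′ to a γ-lactone (gem-dimethyl C2 and quaternary C1 favour this) before it can be silylated.
Remark (C3 bromide): a free C1′ oxygen, or an ester or ketone carbonyl at C1′, lies cis to the rear side of C3 and would itself displace a C3 leaving group; the inversion with bromide is therefore run while the C5 and C1′ oxygens are tied in a boronate.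
Remark (ring B halogens): direct bromochlorination of the ring B alkene is expected to follow the trans-diaxial course and give the C3′,C4′ bis-epimer, so the halogens are delivered through a C1′–O–C4′ tether.

Step 1
Reactants: 1 3-methylbut-2-en-1-ol; 2 propanoyl chloride
Product: 3 3-methylbut-2-en-1-yl propanoate
Conditions: Et3N, DMAP (cat.), CH2Cl2, 0 → 23 °C
Reagents that add atoms: propanoyl chloride (2), CCC(Cl)=O
Why: DMAP-catalysed O-acylation of a primary allylic alcohol with an acyl chloride is routine and creates no stereocentre.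

Step 2
Reactants: 3 3-methylbut-2-en-1-yl propanoate
Product: 7 (±)-2,3,3-trimethylpent-4-enoic acid, via lithium enolate 4 (not isolated), via silyl ketene acetal 5 (not isolated), via trimethylsilyl ester 6 (not isolated)
Conditions: LiN(iPr)2 (LDA), THF, −78 °C; TMSCl, −78 → 65 °C; then 1 M HCl
Reagents that add atoms: none
Why: Ireland–Claisen rearrangement, in which the silyl ketene acetal undergoes a chair-like [3,3]-sigmatropic shift that bonds C1 to the dimethyl-substituted allyl terminus (quaternary C2) and leaves the vinyl group that becomes C3; C1 forms racemic, which is harmless because it is later erased as an enolate carbon.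

Step 3
Reactants: 7 (±)-2,3,3-trimethylpent-4-enoic acid
Product: 8 tert-butyl (±)-2,3,3-trimethylpent-4-enoate
Conditions: tert-butyl 2,2,2-trichloroacetimidate, BF3·OEt2 (cat.), cyclohexane/CH2Cl2, 23 °C
Reagents that add atoms: tert-butyl 2,2,2-trichloroacetimidate, CC(C)(C)OC(=N)C(Cl)(Cl)Cl
Why: Acid-catalysed O-tert-butylation with the trichloroacetimidate runs through the tert-butyl cation, so the hindered carboxyl carbon need not be attacked.

Step 4
Reactants: 8 tert-butyl (±)-2,3,3-trimethylpent-4-enoate
Product: 10 tert-butyl (±)-2-bromo-2,3,3-trimethylpent-4-enoate, via lithium enolate 9 (not isolated)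
Conditions: LiN(iPr)2 (LDA), THF, −78 → −30 °C; CBr4, −78 °C; then H2O
Reagents that add atoms: tetrabromomethane, BrC(Br)(Br)Br
Why: Ester enolate bromination, in which the lithium enolate takes electrophilic bromine from CBr4 at C1; the configuration of C1 is irrelevant.

Step 5
Reactants: 10 tert-butyl (±)-2-bromo-2,3,3-trimethylpent-4-enoate
Product: 12 tert-butyl (±)-2-bromo-2,3,3-trimethyl-4-oxobutanoate, via ozonide 11 (not isolated)
Conditions: O3, CH2Cl2, −78 °C; then Me2S, −78 → 23 °C
Reagents that add atoms: ozone, [O-][O+]=O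
Why: Ozonolysis with reductive work-up cleaves the only alkene to the C3 aldehyde, which has no α-hydrogen and therefore cannot lose the β-bromide by elimination.

Step 6
Reactants: 12 tert-butyl (±)-2-bromo-2,3,3-trimethyl-4-oxobutanoate; 13 (+)-B-methoxydiisopinocampheylborane; 14 allylmagnesium bromide
Product: 17 tert-butyl (4R)-2-bromo-4-hydroxy-2,3,3-trimethylhept-6-enoate (both C1 epimers), via allylborane 15 (not isolated), via borinate 16 (not isolated)
Conditions: 13, 14, Et2O, −78 → 23 °C; then 12, −78 °C; then 3 M aq. NaOAc, 30% H2O2, 0 → 23 °C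
Reagents that add atoms: allylmagnesium bromide (14), C=CC[Mg]Br
Why: Brown asymmetric allylboration through a chair Zimmerman–Traxler transition state, in which the isopinocampheyl groups of the (−)-α-pinene series direct allyl transfer to the Re face of the aldehyde and so set C3 as (R) under reagent control for both C1 epimers; the buffered oxidation avoids alkoxide-triggered fragmentation of the γ-bromo alcohol.

Step 7
Reactants: 17 tert-butyl (4R)-2-bromo-4-hydroxy-2,3,3-trimethylhept-6-enoate
Product: 18 tert-butyl (4R)-2-bromo-4-[(tert-butyldimethylsilyl)oxy]-2,3,3-trimethylhept-6-enoate (both C1 epimers)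
Conditions: TBSOTf, 2,6-lutidine, CH2Cl2, −78 → 0 °C (crude 17 used at once)
Reagents that add atoms: tert-butyldimethylsilyl trifluoromethanesulfonate, CC(C)(C)[Si](C)(C)OS(=O)(=O)C(F)(F)F
Why: Silyl ether formation with the silyl triflate reaches the hindered secondary hydroxyl quickly, so the γ-hydroxy ester has no time to lactonise, and no stereocentre is touched.

Step 8
Reactants: 18 tert-butyl (4R)-2-bromo-4-[(tert-butyldimethylsilyl)oxy]-2,3,3-trimethylhept-6-enoate
Product: 20 tert-butyl (4R)-2-bromo-4-[(tert-butyldimethylsilyl)oxy]-2,3,3-trimethyl-6-oxohexanoate (both C1 epimers), via ozonide 19 (not isolated)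
Conditions: O3, CH2Cl2, −78 °C; then Me2S, −78 → 23 °C
Reagents that add atoms: ozone, [O-][O+]=O
Why: Ozonolysis of the terminal alkene with reductive work-up gives the C5 aldehyde, and silyl ether, tertiary bromide and tert-butyl ester are inert to ozone.

Step 9
Reactants: 20 tert-butyl (4R)-2-bromo-4-[(tert-butyldimethylsilyl)oxy]-2,3,3-trimethyl-6-oxohexanoate
Product: 22 tert-butyl (1S,3R,5R)-3-[(tert-butyldimethylsilyl)oxy]-5-hydroxy-1,2,2-trimethylcyclopentane-1-carboxylate, via samarium enolate 21 (not isolated)
Conditions: SmI2 (2.5 equiv), THF, −78 → −40 °C, slow addition of 20; then pH 7 phosphate buffer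
Reagents that add atoms: none
Why: Two single-electron transfers from divalent samarium cleave the C1–Br bond and give a trivalent samarium ester enolate under neutral conditions, which adds to the C5 aldehyde; the closest known reaction type is the SmI2-mediated intramolecular Reformatsky reaction. Ring A closes in a 5-(enolexo)-exo-trig mode, helped by the gem-dimethyl group at C2. C1 is set relative to C5 by the samarium bridge between enolate oxygen and aldehyde oxygen in a closed transition state, which holds the ester carbon and the C5 oxygen on the same ring face. C5 is set relative to C3 because the bulky silyloxy group takes the pseudoequatorial site of the envelope, anti to the forming C5–O(Sm) bond, so C3–O ends trans to C5–O. The step needs chemoselectivity for the bromide over the enolisable aldehyde, secured by the much easier reduction of an α-bromo ester at −78 °C without HMPA, and stereoconvergence, secured because both C1 epimers give the same planar enolate.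

Step 10
Reactants: 22 tert-butyl (1S,3R,5R)-3-[(tert-butyldimethylsilyl)oxy]-5-hydroxy-1,2,2-trimethylcyclopentane-1-carboxylate
Product: 23 tert-butyl 3,5-bis[(tert-butyldimethylsilyl)oxy]-1,2,2-trimethylcyclopentane-1-carboxylate (configuration as in 22)
Conditions: TBSOTf, 2,6-lutidine, CH2Cl2, 0 °C
Reagents that add atoms: tert-butyldimethylsilyl trifluoromethanesulfonate, CC(C)(C)[Si](C)(C)OS(=O)(=O)C(F)(F)F
Why: Silyl ether protection of the C5 hydroxyl blocks retro-aldol opening of ring A and permits the later oxidations; no stereocentre is affected.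

Step 11
Reactants: 23 tert-butyl 3,5-bis[(tert-butyldimethylsilyl)oxy]-1,2,2-trimethylcyclopentane-1-carboxylate
Product: 24 {3,5-bis[(tert-butyldimethylsilyl)oxy]-1,2,2-trimethylcyclopentyl}methanol (configuration as in 22)
Conditions: LiAlH4, THF, 0 → 45 °C; then H2O, 15% NaOH (Fieser work-up)
Reagents that add atoms: none
Why: LiAlH4 reduction of an ester to the primary alcohol, the small hydride reaching even this neopentylic tert-butyl ester while silyl ethers stay intact.

Step 12
Reactants: 24 {3,5-bis[(tert-butyldimethylsilyl)oxy]-1,2,2-trimethylcyclopentyl}methanol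
Product: 25 3,5-bis[(tert-butyldimethylsilyl)oxy]-1,2,2-trimethylcyclopentane-1-carbaldehyde (configuration as in 22)
Conditions: Dess–Martin periodinane, NaHCO3, CH2Cl2, 0 → 23 °C
Reagents that add atoms: none
Why: Dess–Martin oxidation of the primary alcohol gives the C1′ aldehyde, which cannot epimerise because C1 is quaternary.

Step 13
Reactants: 25 3,5-bis[(tert-butyldimethylsilyl)oxy]-1,2,2-trimethylcyclopentane-1-carbaldehyde; 26 4-bromo-2-methylbut-1-ene
Product: 28 1-{3,5-bis[(tert-butyldimethylsilyl)oxy]-1,2,2-trimethylcyclopentyl}-4-methylpent-4-en-1-ol (both C1′ epimers), via Grignard reagent 27 (not isolated)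
Conditions: 26, Mg, THF, 40 °C; then 25, THF, −78 → 0 °C; then H2O
Reagents that add atoms: 4-bromo-2-methylbut-1-ene (26), CC(=C)CCBr
Why: Grignard addition to the aldehyde installs C6′, C5′, C4′ and the C4′ methyl group, the new carbinol centre being a mixture that the next oxidation removes.

Step 14
Reactants: 28 1-{3,5-bis[(tert-butyldimethylsilyl)oxy]-1,2,2-trimethylcyclopentyl}-4-methylpent-4-en-1-ol
Product: 29 1-{3,5-bis[(tert-butyldimethylsilyl)oxy]-1,2,2-trimethylcyclopentyl}-4-methylpent-4-en-1-one (configuration as in 22)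
Conditions: Dess–Martin periodinane, NaHCO3, CH2Cl2, 23 °C
Reagents that add atoms: none
Why: Dess–Martin oxidation of the secondary alcohol gives the C1′ ketone, with no epimerisable centre next to it.

Step 15
Reactants: 29 1-{3,5-bis[(tert-butyldimethylsilyl)oxy]-1,2,2-trimethylcyclopentyl}-4-methylpent-4-en-1-one
Product: 30 1-[3,5-dihydroxy-1,2,2-trimethylcyclopentyl]-4-methylpent-4-en-1-one (C5–OH cis to the acyl group and C3–OH trans to it)
Conditions: 48% aq. HF, MeCN, 23 → 40 °C
Reagents that add atoms: none
Why: Acidic fluoride cleavage of both silyl ethers, chosen because basic fluoride would start retro-aldol cleavage of the β-hydroxy ketone.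

Step 16
Reactants: 30 1-[3,5-dihydroxy-1,2,2-trimethylcyclopentyl]-4-methylpent-4-en-1-one; 14 allylmagnesium bromide
Product: 31 (4R)-4-[3,5-dihydroxy-1,2,2-trimethylcyclopentyl]-7-methylocta-1,7-dien-4-ol (ring A as in 30)
Conditions: 14 (4.5 equiv), Et2O, −78 °C; then H2O
Reagents that add atoms: allylmagnesium bromide (14), C=CC[Mg]Br
Why: Chelation-controlled Grignard addition, in which the C5 magnesium alkoxide ties the ketone oxygen into a six-membered chelate cis-fused to ring A and allyl enters from the face flanked by the C1 methyl group, opposite the gem-dimethyl carbon C2 (the Felkin–Anh model predicts the same face), which sets C1′ as (R).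

Step 17
Reactants: 31 (4R)-4-[3,5-dihydroxy-1,2,2-trimethylcyclopentyl]-7-methylocta-1,7-dien-4-ol
Product: 32 (1R)-1-[(1S,3R,5R)-3,5-dihydroxy-1,2,2-trimethylcyclopentyl]-4-methylcyclohex-3-en-1-ol
Conditions: second-generation Grubbs catalyst (5 mol%), CH2Cl2, 40 °C
Reagents that add atoms: none
Why: Ring-closing olefin metathesis between the allyl group and the 1,1-disubstituted alkene closes ring B as a cyclohexene with the trisubstituted C3′=C4′ bond, driven by loss of ethene and tolerant of free hydroxyls.

Step 18
Reactants: 32 (1R)-1-[(1S,3R,5R)-3,5-dihydroxy-1,2,2-trimethylcyclopentyl]-4-methylcyclohex-3-en-1-ol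
Product: 36 (1R)-1-[(1S,3S,5R)-3-bromo-5-hydroxy-1,2,2-trimethylcyclopentyl]-4-methylcyclohex-3-en-1-ol, via phenylboronate 33 (not isolated), via triflate 34 (not isolated), via bromo boronate 35 (not isolated)
Conditions: PhB(OH)2, toluene, reflux (Dean–Stark); then Tf2O (1.1 equiv), 2,6-lutidine, CH2Cl2, −40 °C; then Bu4NBr, toluene, −40 → 23 °C; then 30% H2O2, aq. NaHCO3, THF, 0 °C
Reagents that add atoms: tetrabutylammonium bromide, CCCC[N+](CCCC)(CCCC)CCCC.[Br-]
Why: A transient cyclic phenylboronate on the cis-1,3-diol (C5–OH and C1′–OH) leaves only C3–OH free and makes the C1′ oxygen non-nucleophilic, so that triflate formation and SN2 displacement by bromide invert C3 (oxygen up to bromine down, cis to C5–O) without transannular ether formation, as in the known inversions of neopentylic cyclopentanols such as steroid C17 alcohols.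

Step 19
Reactants: 36 (1R)-1-[(1S,3S,5R)-3-bromo-5-hydroxy-1,2,2-trimethylcyclopentyl]-4-methylcyclohex-3-en-1-ol
Product: 37 2-endo-bromo-4-[(1S,3S,5R)-3-bromo-5-hydroxy-1,2,2-trimethylcyclopentyl]-1-methyl-7-oxabicyclo[2.2.1]heptane (C1′–O–C4′ bridge with C3′–Br anti to the bridge)
Conditions: NBS, CH2Cl2, 0 °C, dark
Reagents that add atoms: N-bromosuccinimide, O=C1CCC(=O)N1Br
Why: Bromoetherification, in which bromonium ions form reversibly and only the one on the face opposite the C1′ hydroxyl is captured by that hydroxyl at the tertiary C4′ (Markovnikov, transannular 1,4-closure as in cineole formation), which places bromine at C3′ anti to oxygen.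

Step 20
Reactants: 37 2-endo-bromo-4-[(1S,3S,5R)-3-bromo-5-hydroxy-1,2,2-trimethylcyclopentyl]-1-methyl-7-oxabicyclo[2.2.1]heptane
Product: 40 (1R,3S,4S)-3-bromo-1-[(1S,3S,5R)-3-bromo-5-hydroxy-1,2,2-trimethylcyclopentyl]-4-chloro-4-methylcyclohexan-1-ol, via dichloroborinate 38 (not isolated), via chloroborate 39 (not isolated)
Conditions: BCl3 (2.2 equiv), CH2Cl2, −78 → −40 °C; then H2O, THF, 0 °C
Reagents that add atoms: boron trichloride, ClB(Cl)Cl
Why: Lewis acid cleavage of a tertiary ether to the alkyl chloride with neighbouring-group participation, in which boron bound to the C5 oxygen coordinates the bridging oxygen, the antiperiplanar C3′ bromine assists heterolysis of the C4′–O bond by re-forming the bromonium ion, and chloride returns from boron to C4′ on the face that oxygen left (net retention at C4′, trans to bromine), the six-membered cyclic chloroborate then being hydrolysed.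

Compound list
1 | 3-methylbut-2-en-1-ol | CC(C)=CCO | starting material
2 | propanoyl chloride | CCC(Cl)=O | starting material
3 | 3-methylbut-2-en-1-yl propanoate | CCC(=O)OCC=C(C)C | intermediate
4 | lithium enolate of 3 | CC=C([O-])OCC=C(C)C.[Li+] | intermediate
5 | trimethylsilyl ketene acetal of 3 (double-bond geometry without consequence) | CC=C(O[Si](C)(C)C)OCC=C(C)C | intermediate
6 | trimethylsilyl (±)-2,3,3-trimethylpent-4-enoate | CC(C(=O)O[Si](C)(C)C)C(C)(C)C=C | intermediate
7 | (±)-2,3,3-trimethylpent-4-enoic acid | CC(C(=O)O)C(C)(C)C=C | intermediate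
8 | tert-butyl (±)-2,3,3-trimethylpent-4-enoate | CC(C(=O)OC(C)(C)C)C(C)(C)C=C | intermediate
9 | lithium enolate of 8 | CC(=C([O-])OC(C)(C)C)C(C)(C)C=C.[Li+] | intermediate
10 | tert-butyl (±)-2-bromo-2,3,3-trimethylpent-4-enoate | CC(Br)(C(=O)OC(C)(C)C)C(C)(C)C=C | intermediate
11 | ozonide (1,2,4-trioxolane) of 10 | CC(Br)(C(=O)OC(C)(C)C)C(C)(C)C1OCOO1 | intermediate
12 | tert-butyl (±)-2-bromo-2,3,3-trimethyl-4-oxobutanoate | CC(Br)(C(=O)OC(C)(C)C)C(C)(C)C=O | intermediate
13 | (+)-B-methoxydiisopinocampheylborane (isopinocampheyl groups of the (−)-α-pinene series) | COB([C@H]1C[C@H]2C[C@@H]([C@@H]1C)C2(C)C)[C@H]1C[C@H]2C[C@@H]([C@@H]1C)C2(C)C | starting material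
14 | allylmagnesium bromide | C=CC[Mg]Br | starting material
15 | (+)-B-allyldiisopinocampheylborane | C=CCB([C@H]1C[C@H]2C[C@@H]([C@@H]1C)C2(C)C)[C@H]1C[C@H]2C[C@@H]([C@@H]1C)C2(C)C | intermediate
16 | diisopinocampheylborinate of 17 | CC(Br)(C(=O)OC(C)(C)C)C(C)(C)[C@H](OB([C@H]1C[C@H]2C[C@@H]([C@@H]1C)C2(C)C)[C@H]1C[C@H]2C[C@@H]([C@@H]1C)C2(C)C)CC=C | intermediate
17 | tert-butyl (4R)-2-bromo-4-hydroxy-2,3,3-trimethylhept-6-enoate (both C1 epimers; chain C2 = C1, chain C4 = C3) | CC(Br)(C(=O)OC(C)(C)C)C(C)(C)[C@H](O)CC=C | intermediate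
18 | tert-butyl (4R)-2-bromo-4-[(tert-butyldimethylsilyl)oxy]-2,3,3-trimethylhept-6-enoate (both C1 epimers) | CC(Br)(C(=O)OC(C)(C)C)C(C)(C)[C@H](O[Si](C)(C)C(C)(C)C)CC=C | intermediate
19 | ozonide (1,2,4-trioxolane) of 18 | CC(Br)(C(=O)OC(C)(C)C)C(C)(C)[C@H](O[Si](C)(C)C(C)(C)C)CC1OCOO1 | intermediate
20 | tert-butyl (4R)-2-bromo-4-[(tert-butyldimethylsilyl)oxy]-2,3,3-trimethyl-6-oxohexanoate (both C1 epimers; chain C6 = C5) | CC(Br)(C(=O)OC(C)(C)C)C(C)(C)[C@H](O[Si](C)(C)C(C)(C)C)CC=O | intermediate
21 | samarium ester enolate of 20 (diiodosamarium bound to the enolate oxygen) | CC(=C(O[Sm](I)I)OC(C)(C)C)C(C)(C)[C@H](O[Si](C)(C)C(C)(C)C)CC=O | intermediate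
22 | tert-butyl (1S,3R,5R)-3-[(tert-butyldimethylsilyl)oxy]-5-hydroxy-1,2,2-trimethylcyclopentane-1-carboxylate (C5–OH cis to the ester, C3–OTBS trans to both) | CC1(C)[C@H](O[Si](C)(C)C(C)(C)C)C[C@@H](O)[C@@]1(C)C(=O)OC(C)(C)C | intermediate
23 | tert-butyl 3,5-bis[(tert-butyldimethylsilyl)oxy]-1,2,2-trimethylcyclopentane-1-carboxylate (configuration as in 22) | CC1(C)[C@H](O[Si](C)(C)C(C)(C)C)C[C@@H](O[Si](C)(C)C(C)(C)C)[C@@]1(C)C(=O)OC(C)(C)C | intermediate
24 | {3,5-bis[(tert-butyldimethylsilyl)oxy]-1,2,2-trimethylcyclopentyl}methanol (configuration as in 22) | CC1(C)[C@H](O[Si](C)(C)C(C)(C)C)C[C@@H](O[Si](C)(C)C(C)(C)C)[C@@]1(C)CO | intermediate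
25 | 3,5-bis[(tert-butyldimethylsilyl)oxy]-1,2,2-trimethylcyclopentane-1-carbaldehyde (configuration as in 22) | CC1(C)[C@H](O[Si](C)(C)C(C)(C)C)C[C@@H](O[Si](C)(C)C(C)(C)C)[C@@]1(C)C=O | intermediate
26 | 4-bromo-2-methylbut-1-ene | CC(=C)CCBr | starting material
27 | (3-methylbut-3-en-1-yl)magnesium bromide | CC(=C)CC[Mg]Br | intermediate
28 | 1-{3,5-bis[(tert-butyldimethylsilyl)oxy]-1,2,2-trimethylcyclopentyl}-4-methylpent-4-en-1-ol (both C1′ epimers; ring A as in 22) | CC1(C)[C@H](O[Si](C)(C)C(C)(C)C)C[C@@H](O[Si](C)(C)C(C)(C)C)[C@@]1(C)C(O)CCC(C)=C | intermediate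
29 | 1-{3,5-bis[(tert-butyldimethylsilyl)oxy]-1,2,2-trimethylcyclopentyl}-4-methylpent-4-en-1-one (ring A as in 22) | CC1(C)[C@H](O[Si](C)(C)C(C)(C)C)C[C@@H](O[Si](C)(C)C(C)(C)C)[C@@]1(C)C(=O)CCC(C)=C | intermediate
30 | 1-[3,5-dihydroxy-1,2,2-trimethylcyclopentyl]-4-methylpent-4-en-1-one (C5–OH cis to the acyl group, C3–OH trans) | CC1(C)[C@H](O)C[C@@H](O)[C@@]1(C)C(=O)CCC(C)=C | intermediate
31 | (4R)-4-[3,5-dihydroxy-1,2,2-trimethylcyclopentyl]-7-methylocta-1,7-dien-4-ol (ring A as in 30; C1′ is chain C4) | CC1(C)[C@H](O)C[C@@H](O)[C@@]1(C)[C@](O)(CC=C)CCC(C)=C | intermediate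
32 | (1R)-1-[(1S,3R,5R)-3,5-dihydroxy-1,2,2-trimethylcyclopentyl]-4-methylcyclohex-3-en-1-ol | CC1(C)[C@H](O)C[C@@H](O)[C@@]1(C)[C@@]1(O)CCC(C)=CC1 | intermediate
33 | cyclic phenylboronate of 32 across the C5 and C1′ oxygens (C3–OH free) | CC1(C)[C@H](O)C[C@@H](OB2c3ccccc3)[C@@]1(C)[C@@]1(O2)CCC(C)=CC1 | intermediate
34 | C3 triflate of 33 | CC1(C)[C@H](OS(=O)(=O)C(F)(F)F)C[C@@H](OB2c3ccccc3)[C@@]1(C)[C@@]1(O2)CCC(C)=CC1 | intermediate
35 | cyclic phenylboronate of 36 (C3–Br down, inverted) | CC1(C)[C@@H](Br)C[C@@H](OB2c3ccccc3)[C@@]1(C)[C@@]1(O2)CCC(C)=CC1 | intermediate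
36 | (1R)-1-[(1S,3S,5R)-3-bromo-5-hydroxy-1,2,2-trimethylcyclopentyl]-4-methylcyclohex-3-en-1-ol | CC1(C)[C@@H](Br)C[C@@H](O)[C@@]1(C)[C@@]1(O)CCC(C)=CC1 | intermediate
37 | 2-endo-bromo-4-[(1S,3S,5R)-3-bromo-5-hydroxy-1,2,2-trimethylcyclopentyl]-1-methyl-7-oxabicyclo[2.2.1]heptane (C1′–O–C4′ bridge; C3′–Br anti to the bridge) | CC1(C)[C@@H](Br)C[C@@H](O)[C@@]1(C)[C@@]12CC[C@](C)(O2)[C@@H](Br)C1 | intermediate
38 | C5 O-dichloroboryl derivative of 37 | CC1(C)[C@@H](Br)C[C@@H](OB(Cl)Cl)[C@@]1(C)[C@@]12CC[C@](C)(O2)[C@@H](Br)C1 | intermediate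
39 | cyclic chloroborate of 40 across the C5 and C1′ oxygens | CC1(C)[C@@H](Br)C[C@@H](OB2Cl)[C@@]1(C)[C@@]1(O2)CC[C@](C)(Cl)[C@@H](Br)C1 | intermediate
40 | (1R,3S,4S)-3-bromo-1-[(1S,3S,5R)-3-bromo-5-hydroxy-1,2,2-trimethylcyclopentyl]-4-chloro-4-methylcyclohexan-1-ol | CC1(C)[C@@H](Br)C[C@@H](O)[C@@]1(C)[C@@]1(O)CC[C@](C)(Cl)[C@@H](Br)C1 | target

Total step count: 20.
Longest linear sequence: 20 steps (1 → 40); compounds 2, 13, 14 and 26 are bought.

The three steps most likely to fail, in route order:

Step 9. What may go wrong: incomplete facial discrimination at the aldehyde during closure, so that the C5 epimer forms alongside 22, or quenching of the enolate before it closes. The fallback sets out from 22 obtained as a C5 epimer mixture. Dess–Martin oxidation would merge both epimers into the β-keto ester F1. Reduction with NaBH4 in MeOH at −40 °C should then deliver hydride from the face of the C1 methyl group, away from the tert-butyl ester, and return the cis hydroxy ester. The route is rejoined at 22. C5 would then be set by ketone reduction and no longer by the aldol closure.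

Step 18. What may go wrong: slow backside entry of bromide at the neopentylic C3 from the more crowded ring face, with elimination towards C4 taking over. The fallback sets out from 33. Dess–Martin oxidation of its only free hydroxyl would give the C3 ketone F2. Anhydrous hydrazine (THF, 4 Å sieves) should convert this into the hydrazone F3, and CuBr2 with LiOtBu into the geminal dibromide F4. One equivalent of Bu3SnH (Et3B, air, toluene, −78 °C) should then remove one bromine through the C3 radical, which takes hydrogen from the less hindered upper face and leaves the remaining bromine down. This gives 35, where the route is rejoined. No nucleophile has to reach the crowded face in this variant, since C3 is set by hydrogen-atom delivery.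

Step 20. What may go wrong: heterolysis at the other bridgehead bond (C1′–O) with skeletal rearrangement, or loss of the bromonium memory at C4′. The fallback sets out from 35, taken on without the oxidative release of step 18. Direct anti bromochlorination of the ring B alkene with Bu4N[BrCl2] in CH2Cl2 at −78 °C would be tried, the boronate keeping the C1′ oxygen from closing an ether. This would give the bromochloride boronate F5 after separation from its C3′,C4′ bis-epimer. H2O2 with NaHCO3 then releases the diol and the route is rejoined at 40. The facial course is substrate-controlled in this variant and is expected to favour the unwanted bis-epimer, so a separation has to be accepted.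

Further compounds
F1 | step 9 | tert-butyl (1S,3R)-3-[(tert-butyldimethylsilyl)oxy]-1,2,2-trimethyl-5-oxocyclopentane-1-carboxylate | CC1(C)[C@H](O[Si](C)(C)C(C)(C)C)CC(=O)[C@@]1(C)C(=O)OC(C)(C)C
F2 | step 18 | C3 ketone of phenylboronate 33 | CC1(C)C(=O)C[C@@H](OB2c3ccccc3)[C@@]1(C)[C@@]1(O2)CCC(C)=CC1
F3 | step 18 | C3 hydrazone of F2 | CC1(C)C(=NN)C[C@@H](OB2c3ccccc3)[C@@]1(C)[C@@]1(O2)CCC(C)=CC1
F4 | step 18 | C3 geminal dibromide (phenylboronate) | CC1(C)C(Br)(Br)C[C@@H](OB2c3ccccc3)[C@@]1(C)[C@@]1(O2)CCC(C)=CC1
F5 | step 20 | cyclic phenylboronate of 40 across the C5 and C1′ oxygens | CC1(C)[C@@H](Br)C[C@@H](OB2c3ccccc3)[C@@]1(C)[C@@]1(O2)CC[C@](C)(Cl)[C@@H](Br)C1
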